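**Plan**
- Retrosynthesis cuts the cyclohexenedione (C1 ketone beside the CH2, C2 carrying the coumarin, C3 =CH, C4 ketone, C5 carbinol, C6 CH2) at the C2=C3 double bond and at the C5–C6 bond. This gives a C2–C1–C6 ketone (coumarin-3-yl acetone) and a C3–C4–C5 vicinal tricarbonyl (aldehyde, ketone, prenyl ketone).
- The feature that allows this: C2 is a CH2 between coumarin C3 and the C1 carbonyl, so it is acidic and condenses with an aldehyde at C3. The tertiary alcohol C5 is β to C1, so it is the aldol of the C6 methyl onto a C5 ketone that the C4 carbonyl activates and chelates.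
- Forward order: the coumarin ring is made first (salicylaldehyde plus α-angelica lactone). The tricarbonyl is built by dithiane umpolung (prenyl bromide, then methyl dimethoxyacetate) and kept as a bis-ketal. The carbocycle is closed last, in one flask, giving the target directly.
- Helpers: the dithiane (acyl anion for C5) is exchanged for a dimethyl ketal, and both ketals are hydrolysed just before the ring-forming event.
- Stereochemistry: the only stereocentre (C5, R) is set in the ring-closing aldol by a chiral copper bis(oxazoline) complex bound to the C4/C5 diketone.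

Key step: step 5

Remark: the stereocentre of the target is read as R; compound 13 is drawn as the free tricarbonyl although it should exist mainly as its hydrates.

Step 1
Reactants: 1 2-hydroxy-4-methoxybenzaldehyde; 2 α-angelica lactone (5-methylfuran-2(3H)-one)
Product: 4 7-methoxy-3-(2-oxopropyl)-2H-chromen-2-one, via arylidene butenolide 3 (not isolated)
Conditions: Et3N (0.3 equiv), EtOH, 25 → 60 °C
Reagents that add atoms: none
Why: Knoevenagel-type aldol condensation at the C3 methylene of 2 (deprotonated to an aromatic 2-oxidofuran) should give 3, whose ortho phenol then opens the enol lactone by transesterification (the usual coumarin ring closure), and the released enol tautomerises to the methyl ketone; no stereocentre is formed.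

Step 2
Reactants: 5 1,3-dithiane; 6 1-bromo-3-methylbut-2-ene (prenyl bromide)
Product: 8 2-(3-methylbut-2-en-1-yl)-1,3-dithiane, via 2-lithio-1,3-dithiane 7 (not isolated)
Conditions: n-BuLi, THF, −30 °C; then 6, −78 °C → rt
Reagents that add atoms: none
Why: Corey–Seebach alkylation: the lithiated dithiane should displace bromide from the primary allylic carbon in an SN2 reaction, so the prenyl group arrives unrearranged.

Step 3
Reactants: 8 2-(3-methylbut-2-en-1-yl)-1,3-dithiane; 9 methyl 2,2-dimethoxyacetate
Product: 11 2,2-dimethoxy-1-[2-(3-methylbut-2-en-1-yl)-1,3-dithian-2-yl]ethan-1-one, via lithiated dithiane 10 (not isolated)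
Conditions: n-BuLi, THF, −30 °C; then added to 9 (2 equiv), THF, −78 °C; H2O
Reagents that add atoms: none
Why: Corey–Seebach acylation: the 2-lithio derivative should add to the dialkoxy-activated ester and the adduct collapse to a ketone that is too hindered (quaternary dithiane carbon on one side, acetal on the other) for a second addition.

Step 4
Reactants: 11 2,2-dimethoxy-1-[2-(3-methylbut-2-en-1-yl)-1,3-dithian-2-yl]ethan-1-one
Product: 12 1,1,3,3-tetramethoxy-6-methylhept-5-en-2-one
Conditions: PhI(OCOCF3)2 (1.5 equiv), MeOH, 0 °C → rt; then aq. NaHCO3
Reagents that add atoms: methanol, CO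
Why: Oxidative dethioacetalisation with a hypervalent iodine reagent: S-activation opens the dithiane to a thionium ion that methanol traps twice, which should give the dimethyl ketal and 1,2-dithiolane; the ketal is made instead of the free diketone so that the CH2 next to the future C5 carbonyl cannot enolise on storage.

Step 5
Reactants: 4 7-methoxy-3-(2-oxopropyl)-2H-chromen-2-one; 12 1,1,3,3-tetramethoxy-6-methylhept-5-en-2-one
Product: 15 (5R)-5-hydroxy-2-(7-methoxy-2-oxo-2H-chromen-3-yl)-5-(3-methylbut-2-en-1-yl)cyclohex-2-ene-1,4-dione, via tricarbonyl aldehyde 13 (not isolated), via ene-trione 14 (not isolated)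
Conditions: a) 12, sulfonic acid resin (Amberlyst-15, H+ form), THF–H2O (5:1), 45 °C, then filter and evaporate with toluene; b) 4, Cu(OTf)2 (10 mol %), (R,R)-tBu-box [2,2'-(propane-2,2-diyl)bis((4R)-4-tert-butyl-4,5-dihydrooxazole)] (11 mol %), Et3N (10 mol %), 4 Å MS, THF, −20 → 0 °C
Reagents that add atoms: water, O
Why: Proposed new method: hydrolysis frees both masked carbonyls of 12 to give 13, whose aldehyde (the least hindered carbonyl, bound to the divalent copper centre together with the neighbouring ketone oxygen) should condense with the acidic, coumarin-conjugated CH2 of 4 by aldol addition and E1cB loss of water, a Knoevenagel condensation that makes the C2=C3 bond and gives 14. In 14 the copper-bound 1,2-diketone acidifies the cross-conjugated acetyl CH3 through the ene-dione, and its enol carbon should add to the ketone beside the prenyl CH2 in a 6-(enolexo)-exo-trig aldol that makes the C5–C6 bond and the tertiary alcohol. The closest known reaction types are the Knoevenagel condensation of aryl acetones with glyoxals, the enantioselective Cu(OTf)2/tBu-box aldol addition of enol derivatives to chelating pyruvates and 2,3-diketones, and the Cu(OTf)2/bis(oxazoline)/Et3N nitroaldol reaction of α-keto esters. The stereocentre is controlled by the ligand: in the square-planar diketone chelate the tert-butyl group of the (R,R)-ligand should cover the Si face of the reacting ketone, so the tethered enol adds to the Re face and gives the R alcohol, the mirror image of the sense known for the (S,S)-ligand with pyruvate. Three selectivities are needed: condensation at the aldehyde and not at the central carbonyl of 13 (addition there is reversible and only the aldehyde adduct loses water easily), reaction of 4 at its CH2 and not its CH3 (several pKa units apart), and closure onto the non-conjugated ketone to the six-membered ring and not onto the enone carbonyl to a cyclopentenone (the enone carbonyl is the weaker electrophile and the six-ring product keeps the ene-dione conjugation). Only the Z isomer of 14 can close, the E isomer being fed in by reversible conjugate addition of the amine, and the reaction is stopped cold because the tertiary β-hydroxy ketone of 15 can lose water to the quinone.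

**Compound list**
1 | 2-hydroxy-4-methoxybenzaldehyde | COc1ccc(C=O)c(O)c1 | starting material
2 | α-angelica lactone (5-methylfuran-2(3H)-one) | CC1=CCC(=O)O1 | starting material
3 | (3Z)-3-[(2-hydroxy-4-methoxyphenyl)methylidene]-5-methylfuran-2(3H)-one | COc1ccc(/C=C2\C(=O)OC(C)=C2)c(O)c1 | intermediate
4 | 7-methoxy-3-(2-oxopropyl)-2H-chromen-2-one | COc1ccc2cc(CC(C)=O)c(=O)oc2c1 | intermediate
5 | 1,3-dithiane | C1CSCSC1 | starting material
6 | 1-bromo-3-methylbut-2-ene | CC(C)=CCBr | starting material
7 | 2-lithio-1,3-dithiane | [Li]C1SCCCS1 | intermediate
8 | 2-(3-methylbut-2-en-1-yl)-1,3-dithiane | CC(C)=CCC1SCCCS1 | intermediate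
9 | methyl 2,2-dimethoxyacetate | COC(OC)C(=O)OC | starting material
10 | 2-lithio-2-(3-methylbut-2-en-1-yl)-1,3-dithiane | [Li]C1(CC=C(C)C)SCCCS1 | intermediate
11 | 2,2-dimethoxy-1-[2-(3-methylbut-2-en-1-yl)-1,3-dithian-2-yl]ethan-1-one | COC(OC)C(=O)C1(CC=C(C)C)SCCCS1 | intermediate
12 | 1,1,3,3-tetramethoxy-6-methylhept-5-en-2-one | COC(OC)C(=O)C(OC)(OC)CC=C(C)C | intermediate
13 | 6-methyl-2,3-dioxohept-5-enal | CC(C)=CCC(=O)C(=O)C=O | intermediate
14 | (3Z)-3-(7-methoxy-2-oxo-2H-chromen-3-yl)-9-methyldeca-3,8-diene-2,5,6-trione | CC(=O)/C(c1cc2ccc(OC)cc2oc1=O)=C\C(=O)C(=O)CC=C(C)C | intermediate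
15 | (5R)-5-hydroxy-2-(7-methoxy-2-oxo-2H-chromen-3-yl)-5-(3-methylbut-2-en-1-yl)cyclohex-2-ene-1,4-dione | COc1ccc2cc(C3=CC(=O)[C@@](O)(CC=C(C)C)CC3=O)c(=O)oc2c1 | target

Total steps: 5. Longest linear sequence: 4 steps (steps 2 to 5).

**Steps most likely to fail**

Step 5 (key step). What may go wrong:
- addition of the enol of 4 to the central carbonyl of 13 instead of condensation at the aldehyde;
- self-condensation or migration of the alkene into conjugation in the free tricarbonyl before it is intercepted;
- ring closure outside the chiral complex, which would erode the enantiomeric purity;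
- loss of water from 15 to the quinone.

The fallback uses known reaction types only and sets out from 11 and 4. Aqueous acid (CF3CO2H–H2O–CH2Cl2, 0 °C) should hydrolyse only the dimethyl acetal of 11 and give 2-[2-(3-methylbut-2-en-1-yl)-1,3-dithian-2-yl]-2-oxoacetaldehyde F1, in which the future C5 carbonyl stays locked as the dithiane. Knoevenagel condensation of F1 with 4 (piperidinium acetate, toluene, rt) can then only take place at the aldehyde and should give (2Z)-3-(7-methoxy-2-oxo-2H-chromen-3-yl)-1-[2-(3-methylbut-2-en-1-yl)-1,3-dithian-2-yl]pent-2-ene-1,4-dione F2. Oxidative removal of the dithiane (PhI(OCOCF3)2, MeCN–H2O, NaHCO3, 0 °C) releases 14. This is extracted cold and closed at once with D-proline (DMSO, rt) in a Hajos–Parrish-type intramolecular aldol; by the enamine and carboxylic acid hydrogen-bond model of proline aldol reactions, the D enantiomer should give the R alcohol. The fallback meets the route at 15.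

Step 4. What may go wrong: attack of the iodine reagent on the electron-rich trisubstituted alkene, or incomplete exchange at the crowded, acyl-deactivated carbon leaving mixed O,S-ketals. The fallback sets out from 11. Non-oxidative, alkylative hydrolysis (MeI, CaCO3, MeCN–H2O, 40 °C) should give the free diketo acetal 1,1-dimethoxy-6-methylhept-5-ene-2,3-dione F3. It is not stored but taken straight into part a of step 5, where only the acetal has to be hydrolysed, and it meets the route at 13.

Step 1. What may go wrong: base-induced migration of the double bond of 2 into conjugation and oligomerisation before the condensation, or stalling at 3 when the E isomer cannot lactonise. The fallback sets out from 1. Perkin condensation with succinic anhydride (Et3N, 110 °C) should give 2-(7-methoxy-2-oxo-2H-chromen-3-yl)acetic acid F4. Activation with 1,1'-carbonyldiimidazole and MeNHOMe·HCl gives the Weinreb amide N-methoxy-2-(7-methoxy-2-oxo-2H-chromen-3-yl)-N-methylacetamide F5, and MeMgBr (THF, −78 °C) converts it to 4, where the fallback meets the route.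

**Further compounds**
F1 | step 5 | 2-[2-(3-methylbut-2-en-1-yl)-1,3-dithian-2-yl]-2-oxoacetaldehyde | O=CC(=O)C1(CC=C(C)C)SCCCS1
F2 | step 5 | (2Z)-3-(7-methoxy-2-oxo-2H-chromen-3-yl)-1-[2-(3-methylbut-2-en-1-yl)-1,3-dithian-2-yl]pent-2-ene-1,4-dione | CC(=O)/C(c1cc2ccc(OC)cc2oc1=O)=C\C(=O)C1(CC=C(C)C)SCCCS1
F3 | step 4 | 1,1-dimethoxy-6-methylhept-5-ene-2,3-dione | COC(OC)C(=O)C(=O)CC=C(C)C
F4 | step 1 | 2-(7-methoxy-2-oxo-2H-chromen-3-yl)acetic acid | COc1ccc2cc(CC(=O)O)c(=O)oc2c1
F5 | step 1 | N-methoxy-2-(7-methoxy-2-oxo-2H-chromen-3-yl)-N-methylacetamide | COc1ccc2cc(CC(=O)N(C)OC)c(=O)oc2c1
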